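**Strategy.** Everything rests on the C8–C8′ bond at the centre of the butane-1,4-diol core. C8 and C8′ each carry the same 4-hydroxy-3-methoxybenzyl arm and the same CH2O carbon, so the core is C2-symmetric and is cut into two identical C6C3 halves, as in lignan biosynthesis. The key step is an oxidative homocoupling of the enolate of an N-(3-arylpropanoyl)oxazolidinone. It forms C8–C8′ and sets both stereocentres (R,R) at once, under control of one (S)-auxiliary per half; no ring is formed. Its precursor is a simple acyclic imide of O-benzyl dihydroferulic acid. Reduction gives a diol with homotopic hydroxyls, which is monoferuloylated and debenzylated.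

Key step: step 3

Remark: the target is read as the mono-(E)-ferulate of (8R,8′R)-secoisolariciresinol (lignan numbering: C7 benzylic CH2, C8 methine, C9 CH2O); both stereocentres are R.

**Step 1**
Reactants: 1 3-(4-hydroxy-3-methoxyphenyl)propanoic acid (dihydroferulic acid)
Product: 3 3-[4-(benzyloxy)-3-methoxyphenyl]propanoic acid, via benzyl ester 2 (not isolated)
Conditions: BnBr (2.3 equiv), K2CO3 (2.5 equiv), DMF, 60 °C; then 2 M aq NaOH, MeOH, 60 °C; then HCl to pH 2
Reagents that add atoms: benzyl bromide, BrCc1ccccc1; sodium hydroxide, [Na+].[OH-] (one carboxyl oxygen of 3)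
Why: Williamson O-benzylation of the phenoxide (the carboxylate is benzylated as well) and saponification of the benzyl ester in the same pot should leave only the robust aryl benzyl ether; no stereocentre is involved.

**Step 2**
Reactants: 3 3-[4-(benzyloxy)-3-methoxyphenyl]propanoic acid; 4 (S)-4-isopropyl-1,3-oxazolidin-2-one
Product: 6 (S)-3-{3-[4-(benzyloxy)-3-methoxyphenyl]propanoyl}-4-isopropyl-1,3-oxazolidin-2-one, via pivalic mixed anhydride 5 (not isolated)
Conditions: PivCl (1.05 equiv), Et3N (2.5 equiv), THF, −20 °C; then LiCl (1.1 equiv), 4 (1.0 equiv), −20 °C → rt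
Reagents that add atoms: pivaloyl chloride, CC(C)(C)C(=O)Cl (its acyl group is in 5 only and is lost again on the way to 6)
Why: N-acylation of the oxazolidinone through the pivaloyl mixed anhydride (attack at the less hindered, non-pivaloyl carbonyl, with LiCl/Et3N activation of the N–H) is a standard way to make such imides without strong base.

**Step 3**
Reactants: 6 (S)-3-{3-[4-(benzyloxy)-3-methoxyphenyl]propanoyl}-4-isopropyl-1,3-oxazolidin-2-one (two molecules)
Product: 9 (2R,3R)-2,3-bis[4-(benzyloxy)-3-methoxybenzyl]-1,4-bis[(S)-4-isopropyl-2-oxo-1,3-oxazolidin-3-yl]butane-1,4-dione, via lithium (Z)-enolate 7 (not isolated), via trichlorotitanium (Z)-enolate 8 (not isolated)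
Conditions: LDA (1.1 equiv), THF, −78 °C, 1 h; then TiCl4 (1.1 equiv, 1 M in CH2Cl2), −78 °C → 0 °C
Reagents that add atoms: lithium diisopropylamide, [Li+].CC(C)[N-]C(C)C (lithium of 7 only); titanium tetrachloride, Cl[Ti](Cl)(Cl)Cl (TiCl3 unit of 8 only); none of these atoms remains in 9
Why: LDA should give the chelated lithium (Z)-enolate 7, which TiCl4 converts into the titanium(IV) enolate 8; inner-sphere electron transfer to titanium (Ti(IV) → Ti(III)) then generates a chelated α-carbonyl radical at C8 that combines with a second enolate or radical to form the C8–C8′ σ bond. The closest known reaction type is the oxidative homocoupling of metal enolates of chiral N-acyl oxazolidinones (Ti(IV), Cu(II) or hypervalent iodine as oxidant). No ring is closed. Both stereocentres are created in this one bond formation and each is controlled by its own auxiliary: chelation holds the trigonal C8 in place and the 4-isopropyl group shields one face, so that bonding anti to it gives R at C8 and at C8′ for the (S)-auxiliary, the two inductions reinforcing each other in the C2-symmetric product. The step needs R,R over R,S and S,S selectivity, which the two identical auxiliaries secure and which can be upgraded by separation because all three isomers are diastereomers; it also needs C–C coupling to outrun α-chlorination and dehydrogenation to the cinnamoyl imide, which complete enolate formation before the oxidant is added and the low temperature should favour.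

**Step 4**
Reactants: 9 (2R,3R)-2,3-bis[4-(benzyloxy)-3-methoxybenzyl]-1,4-bis[(S)-4-isopropyl-2-oxo-1,3-oxazolidin-3-yl]butane-1,4-dione
Product: 10 (2R,3R)-2,3-bis[4-(benzyloxy)-3-methoxybenzyl]butane-1,4-diol
Conditions: LiBH4 (5 equiv), MeOH (5 equiv), THF, 0 °C → rt; aq NH4Cl
Reagents that add atoms: none
Why: Reductive cleavage of N-acyl oxazolidinones with LiBH4 (hydride attack at the Li-chelated exocyclic carbonyl) should give both primary alcohols and free the auxiliary for recovery, and these non-basic conditions should not epimerise C8/C8′, which cease to be α-carbonyl centres.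

**Step 5**
Reactants: 11 (E)-3-(4-hydroxy-3-methoxyphenyl)prop-2-enoic acid (ferulic acid)
Product: 13 (E)-3-[4-(benzyloxy)-3-methoxyphenyl]prop-2-enoic acid, via benzyl ester 12 (not isolated)
Conditions: BnBr (2.3 equiv), K2CO3 (2.5 equiv), DMF, 60 °C; then 2 M aq NaOH, MeOH, 60 °C; then HCl to pH 2
Reagents that add atoms: benzyl bromide, BrCc1ccccc1; sodium hydroxide, [Na+].[OH-] (one carboxyl oxygen of 13)
Why: Williamson O-benzylation followed by saponification as in step 1; the (E)-alkene is not touched by carbonate or hydroxide.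

**Step 6**
Reactants: 10 (2R,3R)-2,3-bis[4-(benzyloxy)-3-methoxybenzyl]butane-1,4-diol (3 equiv); 13 (E)-3-[4-(benzyloxy)-3-methoxyphenyl]prop-2-enoic acid (1 equiv)
Product: 15 (2R,3R)-2,3-bis[4-(benzyloxy)-3-methoxybenzyl]-4-hydroxybutyl (E)-3-[4-(benzyloxy)-3-methoxyphenyl]prop-2-enoate, via O-acylisourea 14 (not isolated)
Conditions: DIC (1.1 equiv), DMAP (0.1 equiv), CH2Cl2, 0 °C → rt, slow addition of 13 to 10; unreacted 10 recovered
Reagents that add atoms: N,N'-diisopropylcarbodiimide, CC(C)N=C=NC(C)C (its atoms are in 14 only and leave as the urea)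
Why: In this Steglich esterification the two hydroxyls of C2-symmetric 10 are homotopic, so either one gives the same monoester and only the degree of acylation must be held back, which the excess of diol and the slow addition should do.

**Step 7**
Reactants: 15 (2R,3R)-2,3-bis[4-(benzyloxy)-3-methoxybenzyl]-4-hydroxybutyl (E)-3-[4-(benzyloxy)-3-methoxyphenyl]prop-2-enoate
Product: 16 hanultarin, (2R,3R)-4-hydroxy-2,3-bis(4-hydroxy-3-methoxybenzyl)butyl (E)-3-(4-hydroxy-3-methoxyphenyl)prop-2-enoate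
Conditions: BCl3 (1 M in CH2Cl2, 8 equiv), pentamethylbenzene (10 equiv), CH2Cl2, −78 °C; quench with CHCl3/MeOH at −78 °C
Reagents that add atoms: none
Why: Lewis-acid cleavage of the three aryl benzyl ethers, with pentamethylbenzene trapping the benzyl cation by Friedel–Crafts alkylation, should leave the cinnamate C=C, the ester and the aryl methyl ethers intact at −78 °C, where hydrogenolysis would saturate the alkene.

**Compound list**

1 | 3-(4-hydroxy-3-methoxyphenyl)propanoic acid (dihydroferulic acid) | COc1cc(CCC(=O)O)ccc1O | starting material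
2 | benzyl 3-[4-(benzyloxy)-3-methoxyphenyl]propanoate | COc1cc(CCC(=O)OCc2ccccc2)ccc1OCc1ccccc1 | intermediate (not isolated)
3 | 3-[4-(benzyloxy)-3-methoxyphenyl]propanoic acid | COc1cc(CCC(=O)O)ccc1OCc1ccccc1 | intermediate
4 | (S)-4-isopropyl-1,3-oxazolidin-2-one | CC(C)[C@H]1COC(=O)N1 | starting material
5 | 3-[4-(benzyloxy)-3-methoxyphenyl]propanoic pivalic anhydride | COc1cc(CCC(=O)OC(=O)C(C)(C)C)ccc1OCc1ccccc1 | intermediate (not isolated)
6 | (S)-3-{3-[4-(benzyloxy)-3-methoxyphenyl]propanoyl}-4-isopropyl-1,3-oxazolidin-2-one | COc1cc(CCC(=O)N2[C@@H](C(C)C)COC2=O)ccc1OCc1ccccc1 | intermediate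
7 | lithium (Z)-enolate of 6 | [Li+].COc1cc(C/C=C(\[O-])N2[C@@H](C(C)C)COC2=O)ccc1OCc1ccccc1 | intermediate (not isolated)
8 | trichlorotitanium(IV) (Z)-enolate of 6 | COc1cc(C/C=C(\O[Ti](Cl)(Cl)Cl)N2[C@@H](C(C)C)COC2=O)ccc1OCc1ccccc1 | intermediate (not isolated)
9 | (2R,3R)-2,3-bis[4-(benzyloxy)-3-methoxybenzyl]-1,4-bis[(S)-4-isopropyl-2-oxo-1,3-oxazolidin-3-yl]butane-1,4-dione | O=C([C@H](Cc1ccc(OCc2ccccc2)c(OC)c1)[C@@H](Cc1ccc(OCc2ccccc2)c(OC)c1)C(=O)N1[C@@H](C(C)C)COC1=O)N1[C@@H](C(C)C)COC1=O | intermediate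
10 | (2R,3R)-2,3-bis[4-(benzyloxy)-3-methoxybenzyl]butane-1,4-diol | OC[C@H](Cc1ccc(OCc2ccccc2)c(OC)c1)[C@H](CO)Cc1ccc(OCc2ccccc2)c(OC)c1 | intermediate
11 | (E)-3-(4-hydroxy-3-methoxyphenyl)prop-2-enoic acid (ferulic acid) | COc1cc(/C=C/C(=O)O)ccc1O | starting material
12 | benzyl (E)-3-[4-(benzyloxy)-3-methoxyphenyl]prop-2-enoate | COc1cc(/C=C/C(=O)OCc2ccccc2)ccc1OCc1ccccc1 | intermediate (not isolated)
13 | (E)-3-[4-(benzyloxy)-3-methoxyphenyl]prop-2-enoic acid | COc1cc(/C=C/C(=O)O)ccc1OCc1ccccc1 | intermediate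
14 | O-{(E)-3-[4-(benzyloxy)-3-methoxyphenyl]prop-2-enoyl}-N,N'-diisopropylisourea | COc1cc(/C=C/C(=O)OC(=NC(C)C)NC(C)C)ccc1OCc1ccccc1 | intermediate (not isolated)
15 | (2R,3R)-2,3-bis[4-(benzyloxy)-3-methoxybenzyl]-4-hydroxybutyl (E)-3-[4-(benzyloxy)-3-methoxyphenyl]prop-2-enoate | COc1cc(/C=C/C(=O)OC[C@H](Cc2ccc(OCc3ccccc3)c(OC)c2)[C@H](CO)Cc2ccc(OCc3ccccc3)c(OC)c2)ccc1OCc1ccccc1 | intermediate
16 | hanultarin, (2R,3R)-4-hydroxy-2,3-bis(4-hydroxy-3-methoxybenzyl)butyl (E)-3-(4-hydroxy-3-methoxyphenyl)prop-2-enoate | COc1cc(/C=C/C(=O)OC[C@H](Cc2ccc(O)c(OC)c2)[C@H](CO)Cc2ccc(O)c(OC)c2)ccc1O | target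

**Step count.** Total: 7 steps. Longest linear sequence: 6 steps (1, 2, 3, 4, 6, 7); step 5 is a one-step side branch.

**Steps most likely to fail**

Step 3. The coupling may show incomplete facial control at one of the two carbons (R,S-coupled diastereomer), and the oxidised enolate may be diverted to α-chlorination or dehydrogenation instead of dimerisation. Fallback, from 6 back to 10: the second arm is introduced by enolate benzylation, with each centre under the control of its own auxiliary.
- The sodium enolate of 6 (NaHMDS, THF, −78 °C) is alkylated with tert-butyl bromoacetate (Evans alkylation, attack anti to the isopropyl group) to tert-butyl (3R)-3-[4-(benzyloxy)-3-methoxybenzyl]-4-[(4S)-4-isopropyl-2-oxo-1,3-oxazolidin-3-yl]-4-oxobutanoate F1.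
- The tert-butyl ester is cleaved (TFA, Et3SiH, CH2Cl2, 0 °C) to (3R)-3-[4-(benzyloxy)-3-methoxybenzyl]-4-[(4S)-4-isopropyl-2-oxo-1,3-oxazolidin-3-yl]-4-oxobutanoic acid F2.
- F2 is joined through its pivaloyl mixed anhydride (PivCl, Et3N, then LiCl) to commercial (R)-4-isopropyl-1,3-oxazolidin-2-one to give the mixed bis-imide (4S)-3-{(2R)-2-[4-(benzyloxy)-3-methoxybenzyl]-4-[(4R)-4-isopropyl-2-oxo-1,3-oxazolidin-3-yl]-4-oxobutanoyl}-4-isopropyl-1,3-oxazolidin-2-one F3.
- The CH2 group of F3 is enolised selectively (NaHMDS, −78 °C; the methine proton of the other imide is shielded by allylic strain) and alkylated with 4-(benzyloxy)-3-methoxybenzyl bromide F4, made from the commercial benzyl alcohol with PBr3 in Et2O at 0 °C. Under control of the (R)-auxiliary this should give (2R,3R)-2,3-bis[4-(benzyloxy)-3-methoxybenzyl]-1-[(4R)-4-isopropyl-2-oxo-1,3-oxazolidin-3-yl]-4-[(4S)-4-isopropyl-2-oxo-1,3-oxazolidin-3-yl]butane-1,4-dione F5.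
- LiBH4/MeOH in THF reduces F5 to 10.

Step 6. Over-acylation to the diester may occur, with poor conversion based on the diol if the two acylations are not well separated in rate. Fallback, from 10 back to 15: the stoichiometry problem is moved to a monoprotection.
- 10 is converted through its monosodium alkoxide (NaH, 1.0 equiv, THF; then TBSCl, 1.0 equiv) into (2R,3R)-2,3-bis[4-(benzyloxy)-3-methoxybenzyl]-4-[(tert-butyldimethylsilyl)oxy]butan-1-ol F6.
- F6 is esterified with 13 (DIC, DMAP, CH2Cl2) to (2R,3R)-2,3-bis[4-(benzyloxy)-3-methoxybenzyl]-4-[(tert-butyldimethylsilyl)oxy]butyl (E)-3-[4-(benzyloxy)-3-methoxyphenyl]prop-2-enoate F7.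
- F7 is desilylated (HF·pyridine, THF/pyridine, 0 °C) to 15; an acyl shift between the two oxygens of 15 would be degenerate.

Step 7. Lewis-acid side reactions may accompany benzyl ether cleavage: C-benzylation of the electron-rich rings, O-demethylation, or cyclisation of the hydroxy ester to a tetrahydrofuran with loss of ferulate. Fallback, from 10 and 11 directly to 16: the benzyl groups are removed before the alkene is present and the ester is made enzymatically without protecting groups.
- 10 is hydrogenolysed (H2, Pd/C, EtOAc/MeOH) to (−)-secoisolariciresinol, (2R,3R)-2,3-bis(4-hydroxy-3-methoxybenzyl)butane-1,4-diol F8.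
- Ferulic acid 11 is converted by catalytic transvinylation (vinyl acetate, Pd(OAc)2 or Hg(OAc)2/H2SO4 cat.) into vinyl (E)-3-(4-hydroxy-3-methoxyphenyl)prop-2-enoate (vinyl ferulate) F9.
- F8 (in excess) is acylated with F9 by an immobilised lipase (Candida antarctica lipase B, 2-methylbutan-2-ol, 45 °C, stopped at partial conversion). This enzyme class acylates primary aliphatic hydroxyls and leaves phenols alone, so 16 should form directly.

**Further compounds**

F1 | step 3 | tert-butyl (3R)-3-[4-(benzyloxy)-3-methoxybenzyl]-4-[(4S)-4-isopropyl-2-oxo-1,3-oxazolidin-3-yl]-4-oxobutanoate | CC(C)(C)OC(=O)C[C@@H](Cc1ccc(OCc2ccccc2)c(OC)c1)C(=O)N1[C@@H](C(C)C)COC1=O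
F2 | step 3 | (3R)-3-[4-(benzyloxy)-3-methoxybenzyl]-4-[(4S)-4-isopropyl-2-oxo-1,3-oxazolidin-3-yl]-4-oxobutanoic acid | OC(=O)C[C@@H](Cc1ccc(OCc2ccccc2)c(OC)c1)C(=O)N1[C@@H](C(C)C)COC1=O
F3 | step 3 | (4S)-3-{(2R)-2-[4-(benzyloxy)-3-methoxybenzyl]-4-[(4R)-4-isopropyl-2-oxo-1,3-oxazolidin-3-yl]-4-oxobutanoyl}-4-isopropyl-1,3-oxazolidin-2-one | O=C(C[C@@H](Cc1ccc(OCc2ccccc2)c(OC)c1)C(=O)N1[C@@H](C(C)C)COC1=O)N1[C@H](C(C)C)COC1=O
F4 | step 3 | 4-(benzyloxy)-3-methoxybenzyl bromide | COc1cc(CBr)ccc1OCc1ccccc1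
F5 | step 3 | (2R,3R)-2,3-bis[4-(benzyloxy)-3-methoxybenzyl]-1-[(4R)-4-isopropyl-2-oxo-1,3-oxazolidin-3-yl]-4-[(4S)-4-isopropyl-2-oxo-1,3-oxazolidin-3-yl]butane-1,4-dione | O=C([C@H](Cc1ccc(OCc2ccccc2)c(OC)c1)[C@@H](Cc1ccc(OCc2ccccc2)c(OC)c1)C(=O)N1[C@@H](C(C)C)COC1=O)N1[C@H](C(C)C)COC1=O
F6 | step 6 | (2R,3R)-2,3-bis[4-(benzyloxy)-3-methoxybenzyl]-4-[(tert-butyldimethylsilyl)oxy]butan-1-ol | OC[C@H](Cc1ccc(OCc2ccccc2)c(OC)c1)[C@H](CO[Si](C)(C)C(C)(C)C)Cc1ccc(OCc2ccccc2)c(OC)c1
F7 | step 6 | (2R,3R)-2,3-bis[4-(benzyloxy)-3-methoxybenzyl]-4-[(tert-butyldimethylsilyl)oxy]butyl (E)-3-[4-(benzyloxy)-3-methoxyphenyl]prop-2-enoate | COc1cc(/C=C/C(=O)OC[C@H](Cc2ccc(OCc3ccccc3)c(OC)c2)[C@H](CO[Si](C)(C)C(C)(C)C)Cc2ccc(OCc3ccccc3)c(OC)c2)ccc1OCc1ccccc1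
F8 | step 7 | (−)-secoisolariciresinol, (2R,3R)-2,3-bis(4-hydroxy-3-methoxybenzyl)butane-1,4-diol | OC[C@H](Cc1ccc(O)c(OC)c1)[C@H](CO)Cc1ccc(O)c(OC)c1
F9 | step 7 | vinyl (E)-3-(4-hydroxy-3-methoxyphenyl)prop-2-enoate (vinyl ferulate) | COc1cc(/C=C/C(=O)OC=C)ccc1O
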